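All runs are calculated with made-up constants, noise included.

A plateau in percent does not carry over from one charge to another. The south-west run, charged with 0.18 M of substrate, flattens near 34.6% of product by 8.00 d; the north-east flask, charged with 0.092 M under the same gas, is asked about at 10 d.

| flask | substrate | gas | remark | time |
|---|---|---|---|---|
| north-east | 0.092 M | 15 mM (held) | the very flask that is asked about, followed so far |  |
| south-west | 0.18 M | 15 mM (held) | run made earlier |  |
| flask | 0.092 M | 15 mM (held) |  | 10 d |

north-east run (percent of the substrate charged)

| time / h | product / % | substrate / % |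
|---|---|---|
| 1.50 | 0.6 | 99.0 |
| 4.00 | 3.7 | 96.8 |
| 8.00 | 9.5 | 90.7 |
| 12.0 | 14.5 | 86.0 |
| 20.0 | 23.8 | 75.8 |
| 25.0 | 28.9 | 71.7 |
| 30.0 | 32.1 | 67.2 |

south-west run (percent of the substrate charged)

| time / d | product / % | substrate / % |
|---|---|---|
| 0.625 | 14.2 | 86.1 |
| 0.833 | 19.0 | 81.8 |
| 1.25 | 25.8 | 75.6 |
| 2.08 | 31.1 | 69.0 |
| 3.00 | 33.0 | 67.2 |
| 5.00 | 33.9 | 66.1 |
| 8.00 | 34.6 | 65.3 |

(standard deviation of a reading: 0.3 percentage points)

- at the start none of coupling partner is dissolved
- what was read earlier has a scatter of 0.3 percentage points, one standard deviation
- reactions considered so far: substrate + coupling partner <-> product + by-product; gas <-> coupling partner; coupling partner <-> dormant form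

- product at 10 d, in percent of the substrate charged
- the change that raises the amount of product at 10 d, in percent of the substrate charged most ("none" if none brings more than 2 percentage points) (blue / grey / none)
- amount of product at 10 d, in percent of the substrate charged, after blue

At equal times the north-east run is ahead of the south-west run in percent: it has 23.8% against 19.0% at 20.0 h, and 32.1% against 25.8% at 30.0 h.

For the late end, south-west at 8.00 d reads 0.0330 M as Q, the resting quotient: charge c times x times x over s, where x and s are the fractions found as product and substrate. Product and by-product appear in pairs, so Q is an apparent equilibrium constant times the resting level of coupling partner. At 3.00 d it read 0.0292 M, so I take the latest reading.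

With the same gas I expect the same Q, so the north-east flask, with its smaller charge, ends at a larger fraction. Q/c is 0.359, which gives x = 44.6%. That needs 0.0410 M of coupling partner, less than the 0.0623 M south-west had used by 8.00 d, so I expect the flask to arrive in time.

Blue, doubling the saturation concentration of gas, doubles Q if coupling partner follows saturation, giving 56.1%. Grey, doubling the transfer coefficient of the gas, does not enter Q, so I pick blue.

The forecast gives 44.6%, blue and 56%, holding that “the flask tracks equilibrium”.

The flask gives 44.6%; blue adds 12 percentage points, reaching 56.1%, and grey adds 0 points.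

    substrate + coupling partner ⇌ product + by-product (K = 2.20, k = 6.50 × 10⁻⁴ M⁻¹ s⁻¹)
    gas ⇌ coupling partner, rate k2*(csat - [coupling partner]) (kL = 7.90 × 10⁻⁵ s⁻¹)
    coupling partner ⇌ dormant form (K = 2.10, k = 8.40 × 10⁻⁵ s⁻¹)

The north-east flask has come to rest: its relaxation half-life of 0.120 d is far shorter than 10 d. Product stands at 44.5% at 5.00 d, 44.6% at 10 d and 44.6% at 100 d, and dormant form reads 0.0315 M at 10.0 d and 0.0315 M at 100 d. The answer moves 5 points at a time of 1.89 d or a charge of 0.127 M.

For the neighbour charged with 0.037 M, Q/c is 0.892, so x is 59.8%. That flask gives 59.8%.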